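**Retrosynthetic overview**
1. Target ⇐ hydroxyl-directed epoxidation of the Z C1=C10 alkene of a ten-membered homoallylic alcohol (last C–O bonds).
2. Ten-membered carbocycle (the only carbocyclic ring) ⇐ C9–C10 closure of an acyclic Z-vinyl iodide / primary halide by a new nickel-catalysed reductive coupling.
3. Key step before ring closure: Evans–Tishchenko reaction with cinnamaldehyde, which makes the C6–O cinnamate bond and the anti C8 carbinol together; the C4–C5 cis-oxirane is set just before by hydroxyl-directed epoxidation of the acyclic Z-allylic alcohol.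
4. C6–C7 and both stereocentres by Evans syn-aldol of N-isovaleryl oxazolidinone with a (2Z,6Z)-iodo-dienal; C9 added as chloromethyllithium to the Weinreb amide.
5. Dienal from neryl acetate (supplies the 4Z alkene) by selective ozonolysis and Z-selective iodo-Wittig olefination; ring order: C4–C5 oxirane → carbocycle → C1–C10 oxirane.

Assumption: the SMILES is taken literally, so both oxiranes are cis on the ten-membered ring (C3/C6 cis and C2/C9 cis, i.e. Z-alkene-derived); labels C1–C15 below are the ring positions of the target (oxiranes C1–C10 and C4–C5, cinnamate on C6, isopropyl on C7, OH on C8, methyls C14 on C10 and C15 on C4).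

**Step 1**
Reactants: 1 neryl acetate [(2Z)-3,7-dimethylocta-2,6-dien-1-yl acetate]
Product: 3 (2Z)-3-methyl-6-oxohex-2-en-1-yl acetate, via ozonide 2 (not isolated)
Conditions: O3 (1.0 equiv), CH2Cl2, −78 °C; then Me2S, −78 °C → rt
Reagents that add atoms: ozone, [O-][O+]=O
Why: Chemoselective ozonolysis with reductive work-up cleaves the electron-rich remote trisubstituted alkene, the 2,3-alkene being deactivated by the allylic acetate and keeping its Z geometry.

**Step 2**
Reactants: 3 (2Z)-3-methyl-6-oxohex-2-en-1-yl acetate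
Product: 5 (2Z,6Z)-7-iodo-3-methylocta-2,6-dien-1-ol, via acetate 4 (not isolated)
Conditions: EtPPh3I, n-BuLi, THF, 0 °C; I2, −78 °C; NaN(SiMe3)2, −78 → −20 °C; 3, −78 °C; then K2CO3, MeOH, rt
Reagents that add atoms: ethyltriphenylphosphonium iodide, CC[P+](c1ccccc1)(c1ccccc1)c1ccccc1.[I-]; iodine, [I][I]
Why: Stork–Zhao-type α-iodo Wittig olefination gives the Z iodoalkene under kinetic control (iodine cis to the chain, which later becomes the Z C1=C10 geometry), and the acetate is then removed by base-catalysed transesterification in the same flask.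

**Step 3**
Reactants: 5 (2Z,6Z)-7-iodo-3-methylocta-2,6-dien-1-ol
Product: 6 (2Z,6Z)-7-iodo-3-methylocta-2,6-dienal
Conditions: TEMPO (10 mol %), PhI(OAc)2, CH2Cl2, 0 °C
Reagents that add atoms: none
Why: Oxoammonium (TEMPO/PhI(OAc)2) oxidation of the primary allylic alcohol stops at the aldehyde under near-neutral conditions, so the 2Z enal does not isomerise if used at once.

**Step 4**
Reactants: 6 (2Z,6Z)-7-iodo-3-methylocta-2,6-dienal; 7 (4S)-4-benzyl-3-(3-methylbutanoyl)-1,3-oxazolidin-2-one
Product: 10 (4S)-4-benzyl-3-[(2S,3R,4Z,8Z)-3-hydroxy-9-iodo-5-methyl-2-(propan-2-yl)deca-4,8-dienoyl]-1,3-oxazolidin-2-one, via boron enolate 8 (not isolated), via boron aldolate 9 (not isolated)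
Conditions: 7, Bu2BOTf, i-Pr2NEt, CH2Cl2, 0 °C; 6, −78 → 0 °C; then H2O2, MeOH, pH 7 buffer, 0 °C
Reagents that add atoms: none
Why: Evans syn-aldol reaction in which the Z boron enolate attacks the enal through a Zimmerman–Traxler chair on the face away from the benzyl group, setting C7 and C6 as the syn pair required (C6–O and C7–isopropyl syn).

**Step 5**
Reactants: 10 (4S)-4-benzyl-3-[(2S,3R,4Z,8Z)-3-hydroxy-9-iodo-5-methyl-2-(propan-2-yl)deca-4,8-dienoyl]-1,3-oxazolidin-2-one
Product: 11 (2S,3R,4Z,8Z)-3-hydroxy-9-iodo-N-methoxy-N,5-dimethyl-2-(propan-2-yl)deca-4,8-dienamide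
Conditions: MeNHOMe·HCl, AlMe3, THF, −20 → 0 °C
Reagents that add atoms: N,O-dimethylhydroxylamine hydrochloride, CNOC.Cl
Why: Weinreb transamidation by the aluminium amide, assisted by the free β-hydroxyl, removes the auxiliary without epimerising C7 and leaves an acyl group that accepts exactly one carbon nucleophile.

**Step 6**
Reactants: 11 (2S,3R,4Z,8Z)-3-hydroxy-9-iodo-N-methoxy-N,5-dimethyl-2-(propan-2-yl)deca-4,8-dienamide
Product: 12 (2S,3S)-3-hydroxy-3-[(2R,3S)-3-[(3Z)-4-iodopent-3-en-1-yl]-3-methyloxiran-2-yl]-N-methoxy-N-methyl-2-(propan-2-yl)propanamide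
Conditions: mCPBA (1.05 equiv), CH2Cl2/aq NaHCO3, 0 °C
Reagents that add atoms: mCPBA (3-chloroperoxybenzoic acid), OOC(=O)c1cccc(Cl)c1
Why: Henbest hydroxyl-directed peracid epoxidation, in which A(1,3) strain with the cis C3 chain holds the carbinol C–H in the alkene plane so the hydrogen-bonded peracid delivers oxygen syn to OH, giving the threo (4S,5R) cis-oxirane (about 95:5 expected) while the electron-poor iodoalkene is left alone.

**Step 7**
Reactants: 12 (2S,3S)-3-hydroxy-3-[(2R,3S)-3-[(3Z)-4-iodopent-3-en-1-yl]-3-methyloxiran-2-yl]-N-methoxy-N-methyl-2-(propan-2-yl)propanamide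
Product: 14 (3S,4S)-1-chloro-4-hydroxy-4-[(2R,3S)-3-[(3Z)-4-iodopent-3-en-1-yl]-3-methyloxiran-2-yl]-3-(propan-2-yl)butan-2-one, via lithium hemiaminal chelate 13 (not isolated)
Conditions: ICH2Cl (3 equiv), MeLi·LiBr (3 equiv, slow addition), THF/Et2O, −78 °C; then aqueous work-up
Reagents that add atoms: chloroiodomethane, ClCI
Why: Weinreb ketone synthesis with chloromethyllithium (made by I/Li exchange in the presence of the substrate), where the stable lithium chelate prevents over-addition and releases the chloromethyl ketone (C9 installed) only on work-up, the oxirane and iodoalkene being inert at −78 °C.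

**Step 8**
Reactants: 14 (3S,4S)-1-chloro-4-hydroxy-4-[(2R,3S)-3-[(3Z)-4-iodopent-3-en-1-yl]-3-methyloxiran-2-yl]-3-(propan-2-yl)butan-2-one; 15 (E)-cinnamaldehyde
Product: 17 (1S,2R,3S)-4-chloro-3-hydroxy-1-[(2R,3S)-3-[(3Z)-4-iodopent-3-en-1-yl]-3-methyloxiran-2-yl]-2-(propan-2-yl)butyl (2E)-3-phenylprop-2-enoate, via hemiacetal 16 (not isolated)
Conditions: 15 (6 equiv), SmI2 (30 mol %, pre-stirred with 15 until colourless), THF, −10 °C
Reagents that add atoms: none
Why: Evans–Tishchenko reaction in which the C6 hydroxyl forms a hemiacetal with cinnamaldehyde and trivalent samarium relays its hydride to the C8 ketone through a six-membered chair, creating the C6–O cinnamate bond and the 1,3-anti C8 carbinol in one operation with the two oxygens differentiated.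

**Step 9**
Reactants: 17 (1S,2R,3S)-4-chloro-3-hydroxy-1-[(2R,3S)-3-[(3Z)-4-iodopent-3-en-1-yl]-3-methyloxiran-2-yl]-2-(propan-2-yl)butyl (2E)-3-phenylprop-2-enoate
Product: 19 (1R,2S,3R,4R,6Z,10S)-4-hydroxy-6,10-dimethyl-3-(propan-2-yl)-11-oxabicyclo[8.1.0]undec-6-en-2-yl (2E)-3-phenylprop-2-enoate, via iodohydrin 18 (not isolated)
Conditions: NaI (5 equiv), DMA, 50 °C; then syringe-pump addition (12 h) to NiBr2(MeOCH2CH2OMe) (30 mol %), 4,4'-di-tert-butyl-2,2'-bipyridine (33 mol %), Mn powder (4 equiv), DMA, 40 °C, final 2 mM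
Reagents that add atoms: none
Why: Proposed new method: an intramolecular nickel-catalysed reductive cross-electrophile coupling closes the ten-membered carbocycle at C9–C10, the reasoning being that zerovalent nickel/bipyridine inserts selectively into the C(sp2)–I bond with retention (so the Z geometry of step 2 becomes the ring C1=C10 geometry), a monovalent nickel halide abstracts iodine from the primary iodide of 18 to give the C9 radical, this radical is captured by the tethered divalent vinylnickel and the C–C bond is released by reductive elimination from trivalent nickel, Mn turns the catalyst over, and slow addition keeps the substrate far more dilute than nickel so that ring closure outruns dimerisation while the free hydroxyl, ester and oxirane survive the neutral conditions; the closest known reaction type is the intermolecular nickel/bipyridine-catalysed reductive coupling of vinyl or aryl halides with primary alkyl halides and iodide-opened epoxides, which has not been used to close a medium-sized carbocycle.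

**Step 10**
Reactants: 19 (1R,2S,3R,4R,6Z,10S)-4-hydroxy-6,10-dimethyl-3-(propan-2-yl)-11-oxabicyclo[8.1.0]undec-6-en-2-yl (2E)-3-phenylprop-2-enoate
Product: 20 (1R,4S,6R,7S,8R,9R,11S)-9-hydroxy-4,11-dimethyl-8-(propan-2-yl)-5,12-dioxatricyclo[9.1.0.0^4,6]dodecan-7-yl (2E)-3-phenylprop-2-enoate (CNP0272646.1)
Conditions: VO(acac)2 (10 mol %), t-BuOOH (1.5 equiv), CH2Cl2, 0 °C
Reagents that add atoms: tert-butyl hydroperoxide, CC(C)(C)OO
Why: Vanadium-catalysed hydroxyl-directed epoxidation in which the pentavalent vanadium alkoxide of the C8 hydroxyl delivers oxygen to the homoallylic Z alkene through a chair that the ring forces to be cis-bridged, so the oxirane forms syn (1,3-cis) to the hydroxyl as (1R,10S) and the electron-poor cinnamate alkene is untouched.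

**Compound list**
1 | neryl acetate, (2Z)-3,7-dimethylocta-2,6-dien-1-yl acetate | CC(C)=CCC/C(C)=C\COC(C)=O | starting material
2 | (2Z)-5-(5,5-dimethyl-1,2,4-trioxolan-3-yl)-3-methylpent-2-en-1-yl acetate (secondary ozonide) | CC1(C)OOC(CC/C(C)=C\COC(C)=O)O1 | intermediate
3 | (2Z)-3-methyl-6-oxohex-2-en-1-yl acetate | O=CCC/C(C)=C\COC(C)=O | intermediate
4 | (2Z,6Z)-7-iodo-3-methylocta-2,6-dien-1-yl acetate | CC(=O)OC/C=C(C)\CC/C=C(C)\I | intermediate
5 | (2Z,6Z)-7-iodo-3-methylocta-2,6-dien-1-ol | OC/C=C(C)\CC/C=C(C)\I | intermediate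
6 | (2Z,6Z)-7-iodo-3-methylocta-2,6-dienal | O=C/C=C(C)\CC/C=C(C)\I | intermediate
7 | (4S)-4-benzyl-3-(3-methylbutanoyl)-1,3-oxazolidin-2-one | CC(C)CC(=O)N1C(=O)OC[C@@H]1Cc1ccccc1 | starting material
8 | Z dibutylboron enolate of 7 | CC(C)/C=C(\OB(CCCC)CCCC)N1C(=O)OC[C@@H]1Cc1ccccc1 | intermediate
9 | O-dibutylboryl aldolate of 10 | CC(C)[C@H](C(=O)N1C(=O)OC[C@@H]1Cc1ccccc1)[C@H](OB(CCCC)CCCC)/C=C(C)\CC/C=C(C)\I | intermediate
10 | (4S)-4-benzyl-3-[(2S,3R,4Z,8Z)-3-hydroxy-9-iodo-5-methyl-2-(propan-2-yl)deca-4,8-dienoyl]-1,3-oxazolidin-2-one | CC(C)[C@H](C(=O)N1C(=O)OC[C@@H]1Cc1ccccc1)[C@H](O)/C=C(C)\CC/C=C(C)\I | intermediate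
11 | (2S,3R,4Z,8Z)-3-hydroxy-9-iodo-N-methoxy-N,5-dimethyl-2-(propan-2-yl)deca-4,8-dienamide | CC(C)[C@H](C(=O)N(C)OC)[C@H](O)/C=C(C)\CC/C=C(C)\I | intermediate
12 | (2S,3S)-3-hydroxy-3-[(2R,3S)-3-[(3Z)-4-iodopent-3-en-1-yl]-3-methyloxiran-2-yl]-N-methoxy-N-methyl-2-(propan-2-yl)propanamide | CC(C)[C@H](C(=O)N(C)OC)[C@H](O)[C@H]1O[C@@]1(C)CC/C=C(C)\I | intermediate
13 | dilithium salt of the tetrahedral adduct of 12 with chloromethyllithium (C6 alkoxide, chelated N-methoxy hemiaminal alkoxide) | CC(C)[C@H](C([O-])(CCl)N(C)OC)[C@H]([O-])[C@H]1O[C@@]1(C)CC/C=C(C)\I.[Li+].[Li+] | intermediate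
14 | (3S,4S)-1-chloro-4-hydroxy-4-[(2R,3S)-3-[(3Z)-4-iodopent-3-en-1-yl]-3-methyloxiran-2-yl]-3-(propan-2-yl)butan-2-one | CC(C)[C@H](C(=O)CCl)[C@H](O)[C@H]1O[C@@]1(C)CC/C=C(C)\I | intermediate
15 | (E)-cinnamaldehyde | O=C/C=C/c1ccccc1 | starting material
16 | hemiacetal of the C6 hydroxyl of 14 with 15 (samarium-bound in the flask, drawn free) | CC(C)[C@H](C(=O)CCl)[C@H](OC(O)/C=C/c1ccccc1)[C@H]1O[C@@]1(C)CC/C=C(C)\I | intermediate
17 | (1S,2R,3S)-4-chloro-3-hydroxy-1-[(2R,3S)-3-[(3Z)-4-iodopent-3-en-1-yl]-3-methyloxiran-2-yl]-2-(propan-2-yl)butyl (2E)-3-phenylprop-2-enoate | CC(C)[C@H]([C@H](O)CCl)[C@H](OC(=O)/C=C/c1ccccc1)[C@H]1O[C@@]1(C)CC/C=C(C)\I | intermediate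
18 | (1S,2R,3S)-3-hydroxy-4-iodo-1-[(2R,3S)-3-[(3Z)-4-iodopent-3-en-1-yl]-3-methyloxiran-2-yl]-2-(propan-2-yl)butyl (2E)-3-phenylprop-2-enoate | CC(C)[C@H]([C@H](O)CI)[C@H](OC(=O)/C=C/c1ccccc1)[C@H]1O[C@@]1(C)CC/C=C(C)\I | intermediate
19 | (1R,2S,3R,4R,6Z,10S)-4-hydroxy-6,10-dimethyl-3-(propan-2-yl)-11-oxabicyclo[8.1.0]undec-6-en-2-yl (2E)-3-phenylprop-2-enoate | CC(C)[C@H]1[C@H](OC(=O)/C=C/c2ccccc2)[C@H]2O[C@@]2(C)CC/C=C(C)\C[C@H]1O | intermediate
20 | (1R,4S,6R,7S,8R,9R,11S)-9-hydroxy-4,11-dimethyl-8-(propan-2-yl)-5,12-dioxatricyclo[9.1.0.0^4,6]dodecan-7-yl (2E)-3-phenylprop-2-enoate (CNP0272646.1) | CC(C)[C@H]1[C@H](OC(=O)/C=C/c2ccccc2)[C@H]2O[C@@]2(C)CC[C@H]2O[C@@]2(C)C[C@H]1O | target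

**Step count and risks**
Total step count: 10. Longest linear sequence: 10 steps (1 → 20); 7 and 15 are bought.

The three steps most likely to fail are 9, 8 and 10.

Step 9 (the proposed new ring closure) may give open-chain dimers, hydrodehalogenated material or radical addition to the cinnamate instead of the ten-membered ring. The fallback uses only known reactions and replaces the radical cross-electrophile coupling by a preformed organometallic. It sets out from 17 and comes back at 19. The C8 hydroxyl is silylated (Et3SiOTf, 2,6-lutidine, CH2Cl2, −78 °C) to the triethylsilyl ether F2. Chloride is exchanged for iodide (NaI, butanone, 70 °C) to give the silyl-protected primary iodide F3. Zinc is inserted selectively into the primary C–I bond (activated Zn dust, THF/DMA, 35 °C) to give the alkylzinc iodide F4. The ring is then closed by an intramolecular Negishi alkyl–alkenyl coupling (Pd(PPh3)4, THF, 50 °C, slow addition, 1 mM) to the silylated ten-membered ring F5. Desilylation (HF·pyridine buffered with pyridine, THF, 0 °C) returns 19.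

Step 8 (Evans–Tishchenko on an epoxy α-chloro ketone) may suffer retro-aldol cleavage, loss of chlorine if any divalent samarium survives, or attack of the new samarium alkoxide on the C4–C5 oxirane. The fallback separates acylation from reduction and relies on reagent control. It sets out from 14 and comes back at 17. The C6 hydroxyl is esterified with (E)-cinnamoyl chloride (2,6-lutidine, DMAP cat., CH2Cl2, −20 °C) to the β-cinnamoyloxy chloro ketone F1. The ketone is then reduced by a Corey–Bakshi–Shibata reduction ((S)-B-methyl oxazaborolidine, catecholborane, toluene, −78 °C), with the chloromethyl group as the small substituent so that hydride adds to the face giving the C8 configuration of 17.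

Step 10 may deliver oxygen to the wrong face of the ring alkene, or the vanadium Lewis acid may trigger transannular opening of the C4–C5 oxirane by the C8 hydroxyl. The fallback is a metal-free two-step halohydrin route that places the oxirane oxygen on the face opposite to the one an electrophile attacks. It sets out from 19 and comes back at 20. N-bromosuccinimide in wet THF at 0 °C gives the bromohydrin F6 (bromonium on the exposed face, water at the tertiary C10, bromine at C1). K2CO3 in acetone at rt then closes it with inversion at C1 to 20.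

**Further compounds**
F1 | step 8 | (1S,2S)-4-chloro-1-[(2R,3S)-3-[(3Z)-4-iodopent-3-en-1-yl]-3-methyloxiran-2-yl]-3-oxo-2-(propan-2-yl)butyl (2E)-3-phenylprop-2-enoate | CC(C)[C@H](C(=O)CCl)[C@H](OC(=O)/C=C/c1ccccc1)[C@H]1O[C@@]1(C)CC/C=C(C)\I
F2 | step 9 | O-triethylsilyl ether of 17 | CC(C)[C@H]([C@H](O[Si](CC)(CC)CC)CCl)[C@H](OC(=O)/C=C/c1ccccc1)[C@H]1O[C@@]1(C)CC/C=C(C)\I
F3 | step 9 | O-triethylsilyl ether of 18 | CC(C)[C@H]([C@H](O[Si](CC)(CC)CC)CI)[C@H](OC(=O)/C=C/c1ccccc1)[C@H]1O[C@@]1(C)CC/C=C(C)\I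
F4 | step 9 | alkylzinc iodide formed from F3 at C9 | CC(C)[C@H]([C@H](O[Si](CC)(CC)CC)C[Zn]I)[C@H](OC(=O)/C=C/c1ccccc1)[C@H]1O[C@@]1(C)CC/C=C(C)\I
F5 | step 9 | O-triethylsilyl ether of 19 | CC(C)[C@H]1[C@H](OC(=O)/C=C/c2ccccc2)[C@H]2O[C@@]2(C)CC/C=C(C)\C[C@H]1O[Si](CC)(CC)CC
F6 | step 10 | bromohydrin of 19 (bromine at C1, tertiary hydroxyl at C10, anti) | CC(C)[C@H]1[C@H](OC(=O)/C=C/c2ccccc2)[C@H]2O[C@@]2(C)CC[C@H](Br)[C@](O)(C)C[C@H]1O
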